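Locants: C1 = ring CH bearing the side chain; C2/C3 = butenolide β/α carbons; C4, C5 = cyclopropane CH (C9 = its CH2); C6 = CHMe; C7 = CH2; C8 = CHOH; C10/C11 = lactone C=O/OCH2; C13 = side-chain CH; C14 = CH2OAc.
Enabling feature: in the eight-membered ring C1–C8, C8 (at ketone level) and C3 (α to the lactone carbonyl C10) are both carbonyl-flanked and are joined through C1–C2. This 1,5-dicarbonyl array is what a cyclobutanol retro-aldol leaves behind, and the lactone oxygen already ties C10 to C11 on C2.
Retrosynthesis: remove the acetate and the C8 hydride, re-bond C3–C8 (aldol sense), then cut C2–C3 and C1–C8 ([2+2] sense). This gives a cyclopropane-fused β-acetoxy cyclohexenecarboxylate esterified with the propargylic alcohol C11–C2≡C1–C13; then cut O–C10, the C9 methylene and C3–C10.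
Forward: the six-membered ring comes from (R)-3-methylcyclohexanone and the cyclopropane is added second. Lactone and cyclobutene then close together under light, and the eight-membered ring arises in the same flask by fragmentation of the shared C3–C8 bond.
Stereochemistry: C6 from the chiral pool; C4/C5 by cyclopropanation anti to the C6 methyl; C13 by lipase desymmetrisation of a prochiral diol; C1 by equilibration next to the C8 ketone; C8 by hydride delivery anti to the side chain.

Key step: step 16

Assumption: Pseudomonas fluorescens lipase is taken to acylate the pro-R hydroxymethyl arm of 2-alkylpropane-1,3-diols, as drawn for 13.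

Step 1
Reactants: 1 (R)-3-methylcyclohexanone
Product: 2 methyl (4R)-4-methyl-2-oxocyclohexane-1-carboxylate (keto/enol mixture, C1 of the name undefined)
Conditions: NaH, (MeO)2CO, THF, reflux; AcOH quench
Reagents that add atoms: dimethyl carbonate, COC(=O)OC
Why: Claisen-type carbomethoxylation under equilibrating conditions ends at the enolate of the less crowded β-keto ester, so the future C10 lands on the α-carbon remote from the methyl-bearing C6 (the future C3) and C6 is not touched.

Step 2
Reactants: 2 methyl (4R)-4-methyl-2-oxocyclohexane-1-carboxylate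
Product: 5 methyl (4R)-4-methyl-6-oxocyclohex-1-ene-1-carboxylate, via α-phenylselanyl keto ester 3 (not isolated), via selenoxide 4 (not isolated)
Conditions: PhSeCl, pyridine, CH2Cl2, 0 °C; then 30% H2O2, 0 °C → rt
Reagents that add atoms: phenylselenyl chloride, Cl[Se]c1ccccc1 (PhSe in 3 and 4 only); hydrogen peroxide, OO (O on Se in 4 only)
Why: α-Selenenylation of the β-keto ester at C3 followed by selenoxide syn elimination, which can only run toward C4–H because the other neighbours of C3 are carbonyl carbons.

Step 3
Reactants: 5 methyl (4R)-4-methyl-6-oxocyclohex-1-ene-1-carboxylate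
Product: 6 methyl (4S)-2-acetoxy-4-methylcyclohexa-1,5-diene-1-carboxylate
Conditions: Ac2O, Et3N, DMAP (cat.), CH2Cl2, 0 °C, Ar
Reagents that add atoms: acetic anhydride, CC(=O)OC(C)=O
Why: Deconjugative enol acetylation: the amine removes the γ-proton at C5, the only one that leads to the doubly stabilised β-keto ester enolate, and O-acylation traps it as the dienol acetate with the free alkene now at C4=C5 and C6 unchanged in space (its descriptor changes by priority only).

Step 4
Reactants: 6 methyl (4S)-2-acetoxy-4-methylcyclohexa-1,5-diene-1-carboxylate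
Product: 7 methyl (1R,5S,6R)-3-acetoxy-5-methylbicyclo[4.1.0]hept-2-ene-2-carboxylate
Conditions: Et2Zn, CH2I2, CH2Cl2, −10 °C → rt
Reagents that add atoms: diiodomethane, ICI
Why: Furukawa-type Simmons–Smith cyclopropanation, in which the electrophilic zinc carbenoid prefers the disubstituted C4=C5 to the tetrasubstituted, ester-bearing C8=C3 and adds suprafacially from the face opposite the allylic C6 methyl, setting C4 and C5 together.

Step 5
Reactants: 7 methyl (1R,5S,6R)-3-acetoxy-5-methylbicyclo[4.1.0]hept-2-ene-2-carboxylate
Product: 8 methyl (1R,5S,6R)-5-methyl-3-oxobicyclo[4.1.0]heptane-2-carboxylate (keto/enol mixture, C2 of the name undefined)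
Conditions: K2CO3 (cat.), MeOH, 0 °C
Reagents that add atoms: none
Why: Base-catalysed methanolysis of the activated enol ester is much faster than any attack on the methyl ester and frees the enolisable β-keto ester that the ester exchange of step 14 needs.

Step 6
Reactants: 9 diethyl malonate; 10 5-bromo-2-methylpent-2-ene
Product: 11 diethyl 2-(4-methylpent-3-en-1-yl)malonate
Conditions: NaH, THF–DMF, 0 → 60 °C
Reagents that add atoms: none
Why: Malonic ester alkylation (SN2) of a primary homoallylic bromide, with the malonate in excess to suppress double alkylation.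

Step 7
Reactants: 11 diethyl 2-(4-methylpent-3-en-1-yl)malonate
Product: 12 2-(4-methylpent-3-en-1-yl)propane-1,3-diol
Conditions: LiAlH4, THF, 0 °C → rt
Reagents that add atoms: none
Why: Hydride reduction of both esters gives the prochiral 1,3-diol and leaves the trisubstituted alkene alone.

Step 8
Reactants: 12 2-(4-methylpent-3-en-1-yl)propane-1,3-diol
Product: 13 (2R)-2-(hydroxymethyl)-6-methylhept-5-en-1-yl acetate
Conditions: Pseudomonas fluorescens lipase, vinyl acetate, i-Pr2O, rt
Reagents that add atoms: vinyl acetate, C=COC(C)=O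
Why: Enzymatic desymmetrisation by irreversible transesterification, in which the lipase acylates one enantiotopic hydroxymethyl arm (taken as pro-R) and thereby creates the C13 stereocentre.

Step 9
Reactants: 13 (2R)-2-(hydroxymethyl)-6-methylhept-5-en-1-yl acetate
Product: 14 (2S)-2-{[(tert-butyldimethylsilyl)oxy]methyl}-6-methylhept-5-en-1-yl acetate
Conditions: TBSCl, imidazole, CH2Cl2, 0 °C
Reagents that add atoms: tert-butyldimethylsilyl chloride, CC(C)(C)[Si](C)(C)Cl
Why: Standard silylation of the free primary alcohol is faster than acetyl migration between the two arms, so C13 keeps its integrity.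

Step 10
Reactants: 14 (2S)-2-{[(tert-butyldimethylsilyl)oxy]methyl}-6-methylhept-5-en-1-yl acetate
Product: 15 (2S)-2-{[(tert-butyldimethylsilyl)oxy]methyl}-6-methylhept-5-en-1-ol
Conditions: K2CO3 (cat.), MeOH, 0 °C
Reagents that add atoms: none
Why: Mild methanolysis of the primary acetate at low temperature, under which a primary TBS ether should neither cleave nor migrate.

Step 11
Reactants: 15 (2S)-2-{[(tert-butyldimethylsilyl)oxy]methyl}-6-methylhept-5-en-1-ol
Product: 16 (2R)-2-{[(tert-butyldimethylsilyl)oxy]methyl}-6-methylhept-5-enal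
Conditions: TEMPO (cat.), PhI(OAc)2, CH2Cl2, rt; used crude
Reagents that add atoms: none
Why: Oxoammonium (TEMPO) oxidation stops at the aldehyde and is neutral enough not to epimerise the α-stereocentre C13 or eliminate the β-silyloxy group.

Step 12
Reactants: 16 (2R)-2-{[(tert-butyldimethylsilyl)oxy]methyl}-6-methylhept-5-enal
Product: 17 tert-butyl{[(2S)-2-(2,2-dibromoethenyl)-6-methylhept-5-en-1-yl]oxy}dimethylsilane
Conditions: CBr4, PPh3, CH2Cl2, 0 °C
Reagents that add atoms: carbon tetrabromide, BrC(Br)(Br)Br
Why: First stage of the Corey–Fuchs homologation, a Wittig-type dibromomethylenation that needs no base and so preserves C13.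

Step 13
Reactants: 17 tert-butyl{[(2S)-2-(2,2-dibromoethenyl)-6-methylhept-5-en-1-yl]oxy}dimethylsilane
Product: 19 (4S)-4-{[(tert-butyldimethylsilyl)oxy]methyl}-8-methylnon-7-en-2-yn-1-ol, via lithium acetylide 18 (not isolated)
Conditions: n-BuLi (2.2 equiv), THF, −78 → 0 °C; (CH2O)n, 0 °C → rt; H2O
Reagents that add atoms: formaldehyde (from paraformaldehyde), C=O; n-butyllithium, [Li]CCCC (Li in 18 only)
Why: Second stage of the Corey–Fuchs sequence, in which bromine–lithium exchange and rearrangement give the lithium acetylide, whose addition to formaldehyde installs C11 as the propargylic alcohol.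

Step 14
Reactants: 8 methyl (1R,5S,6R)-5-methyl-3-oxobicyclo[4.1.0]heptane-2-carboxylate; 19 (4S)-4-{[(tert-butyldimethylsilyl)oxy]methyl}-8-methylnon-7-en-2-yn-1-ol
Product: 20 (4S)-4-{[(tert-butyldimethylsilyl)oxy]methyl}-8-methylnon-7-en-2-yn-1-yl (1R,5S,6R)-5-methyl-3-oxobicyclo[4.1.0]heptane-2-carboxylate
Conditions: DMAP (0.3 equiv), toluene, reflux, 4 Å molecular sieves
Reagents that add atoms: none
Why: DMAP-catalysed transesterification of an enolisable β-keto ester, driven by trapping of methanol on the sieves, joins the two fragments through the O–C10 bond without touching silyl ether, alkyne or cyclopropane.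

Step 15
Reactants: 20 propargylic β-keto ester
Product: 21 (4S)-4-{[(tert-butyldimethylsilyl)oxy]methyl}-8-methylnon-7-en-2-yn-1-yl (1R,5S,6R)-3-acetoxy-5-methylbicyclo[4.1.0]hept-2-ene-2-carboxylate
Conditions: Ac2O, Et3N, DMAP (cat.), CH2Cl2, 0 °C → rt
Reagents that add atoms: acetic anhydride, CC(=O)OC(C)=O
Why: O-Acylation of the stabilised β-keto ester enolate (enol acetate formation) fixes the C8=C3 enoate chromophore and masks the C8 oxygen as the group that later triggers the retro-aldol.

Step 16
Reactants: 21 enol acetate propargylic ester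
Product: 24 (1R,4R,5R,6S,13S)-C8-keto butenolide TBS ether, via cyclobutene photoadduct 22 (not isolated), via sodium dienolate 23 (not isolated)
Conditions: hν (medium-pressure Hg lamp, borosilicate filter, λ > 290 nm), MeCN–acetone 9:1, 3 mM, Ar, 40 °C; then NaOMe, MeOH, 0 °C; AcOH quench; Et3N (cat.), rt
Reagents that add atoms: sodium methoxide, [Na+].[O-]C (Na in 23 only)
Why: Proposed new method: acetone transfers triplet energy to the β-acetoxy enoate of 21; C3 then attacks the inner alkyne carbon C2 in a 5-exo-dig radical closure that forms the γ-lactone ring, and after spin inversion the C8 radical couples with the vinyl radical at C1 to close the cyclobutene of 22. Methoxide next removes the tertiary acetate, and the cyclobutenolate cleaves the shared C3–C8 bond in a strain-driven retro-aldol, so the eight-membered ring is opened out of the bicyclo[4.2.0] unit by fragmentation instead of being closed end to end, and the doubly stabilised dienolate 23 results. The closest known reaction type is the De Mayo photocycloaddition–retro-aldol ring expansion of enol esters and dioxinones carrying tethered alkenes or alkynes; an ester oxygen inside the tether and a cyclopropane next to the excited enoate have not been shown. Regioselectivity (C2 to C3, C1 to C8) follows from the three-atom tether, only the minor E rotamer of the ester can close (polar MeCN and gentle warming raise its share, while the excited Z rotamer merely relaxes by twisting of the ring-held C8=C3), and the cyclopropane should hold because the C3 radical is ester-stabilised and is consumed in the first bond formation. The C3 and C8 centres of 22 (drawn for addition anti to C9) vanish again, so the only lasting new stereocentre is C1. It is set by protonation of 23 at C1, which restores the conjugated butenolide, and by amine-catalysed equilibration toward the epimer in which H1 eclipses C2=C3 (least A1,3 strain against C4) and the branched chain lies on the open face beside C9 in the tub-shaped ring fixed by C4, C5 and C6.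

Step 17
Reactants: 24 (1R,4R,5R,6S,13S)-C8-keto butenolide TBS ether
Product: 25 (1R,4R,5R,6S,8S,13S)-C8 alcohol TBS ether
Conditions: NaBH4, CeCl3·7H2O, MeOH, −78 °C
Reagents that add atoms: none
Why: Luche-type 1,2-reduction, in which the cerium salt keeps the medium too weakly basic to enolise the acidic C1–H and hydride reaches C8 from the ring periphery anti to the branched C1 substituent, placing the hydroxyl cis to the side chain (8S).

Step 18
Reactants: 25 (1R,4R,5R,6S,8S,13S)-C8 alcohol TBS ether
Product: 26 (1R,4R,5R,6S,8S,13S)-C8,C14-diol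
Conditions: HF·pyridine, THF, 0 °C → rt
Reagents that add atoms: none
Why: Fluoride-mediated desilylation under mildly acidic conditions removes the primary TBS ether without opening the butenolide or disturbing C1 and C8.

Step 19
Reactants: 26 (1R,4R,5R,6S,8S,13S)-C8,C14-diol
Product: 27 target CNP0267808.2
Conditions: AcCl (1.05 equiv), 2,4,6-collidine, CH2Cl2, −78 °C
Reagents that add atoms: acetyl chloride, CC(=O)Cl
Why: Selective acylation of a primary over a secondary alcohol with acetyl chloride and a hindered pyridine at low temperature, helped here by the crowding of the C8 hydroxyl next to the branched C1 substituent.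

Compound list
1 | (R)-3-methylcyclohexanone (commercial; also the retro-aldol product of (R)-pulegone) | C[C@@H]1CCCC(=O)C1 | starting material
2 | methyl (4R)-4-methyl-2-oxocyclohexane-1-carboxylate | COC(=O)C1CC[C@@H](C)CC1=O | intermediate
3 | methyl (4R)-4-methyl-2-oxo-1-(phenylselanyl)cyclohexane-1-carboxylate | COC(=O)C1([Se]c2ccccc2)CC[C@@H](C)CC1=O | intermediate
4 | methyl (4R)-4-methyl-2-oxo-1-(phenylseleninyl)cyclohexane-1-carboxylate | COC(=O)C1([Se](=O)c2ccccc2)CC[C@@H](C)CC1=O | intermediate
5 | methyl (4R)-4-methyl-6-oxocyclohex-1-ene-1-carboxylate | COC(=O)C1=CC[C@@H](C)CC1=O | intermediate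
6 | methyl (4S)-2-acetoxy-4-methylcyclohexa-1,5-diene-1-carboxylate | CC(=O)OC1=C(C(=O)OC)C=C[C@@H](C)C1 | intermediate
7 | methyl (1R,5S,6R)-3-acetoxy-5-methylbicyclo[4.1.0]hept-2-ene-2-carboxylate (methyl anti to the cyclopropane CH2) | CC(=O)OC1=C(C(=O)OC)[C@@H]2C[C@@H]2[C@@H](C)C1 | intermediate
8 | methyl (1R,5S,6R)-5-methyl-3-oxobicyclo[4.1.0]heptane-2-carboxylate | COC(=O)C1[C@@H]2C[C@@H]2[C@@H](C)CC1=O | intermediate
9 | diethyl malonate | CCOC(=O)CC(=O)OCC | starting material
10 | 5-bromo-2-methylpent-2-ene | CC(C)=CCCBr | starting material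
11 | diethyl 2-(4-methylpent-3-en-1-yl)malonate | CCOC(=O)C(CCC=C(C)C)C(=O)OCC | intermediate
12 | 2-(4-methylpent-3-en-1-yl)propane-1,3-diol | OCC(CO)CCC=C(C)C | intermediate
13 | (2R)-2-(hydroxymethyl)-6-methylhept-5-en-1-yl acetate | CC(=O)OC[C@@H](CO)CCC=C(C)C | intermediate
14 | (2S)-2-{[(tert-butyldimethylsilyl)oxy]methyl}-6-methylhept-5-en-1-yl acetate | CC(=O)OC[C@@H](CO[Si](C)(C)C(C)(C)C)CCC=C(C)C | intermediate
15 | (2S)-2-{[(tert-butyldimethylsilyl)oxy]methyl}-6-methylhept-5-en-1-ol | OC[C@@H](CO[Si](C)(C)C(C)(C)C)CCC=C(C)C | intermediate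
16 | (2R)-2-{[(tert-butyldimethylsilyl)oxy]methyl}-6-methylhept-5-enal | O=C[C@@H](CO[Si](C)(C)C(C)(C)C)CCC=C(C)C | intermediate
17 | tert-butyl{[(2S)-2-(2,2-dibromoethenyl)-6-methylhept-5-en-1-yl]oxy}dimethylsilane | BrC(Br)=C[C@@H](CO[Si](C)(C)C(C)(C)C)CCC=C(C)C | intermediate
18 | lithium acetylide of (3S)-3-{[(tert-butyldimethylsilyl)oxy]methyl}-7-methyloct-6-en-1-yne | [Li]C#C[C@@H](CO[Si](C)(C)C(C)(C)C)CCC=C(C)C | intermediate
19 | (4S)-4-{[(tert-butyldimethylsilyl)oxy]methyl}-8-methylnon-7-en-2-yn-1-ol | OCC#C[C@@H](CO[Si](C)(C)C(C)(C)C)CCC=C(C)C | intermediate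
20 | (4S)-4-{[(tert-butyldimethylsilyl)oxy]methyl}-8-methylnon-7-en-2-yn-1-yl (1R,5S,6R)-5-methyl-3-oxobicyclo[4.1.0]heptane-2-carboxylate | O=C(OCC#C[C@@H](CO[Si](C)(C)C(C)(C)C)CCC=C(C)C)C1[C@@H]2C[C@@H]2[C@@H](C)CC1=O | intermediate
21 | (4S)-4-{[(tert-butyldimethylsilyl)oxy]methyl}-8-methylnon-7-en-2-yn-1-yl (1R,5S,6R)-3-acetoxy-5-methylbicyclo[4.1.0]hept-2-ene-2-carboxylate (key-step precursor) | CC(=O)OC1=C(C(=O)OCC#C[C@@H](CO[Si](C)(C)C(C)(C)C)CCC=C(C)C)[C@@H]2C[C@@H]2[C@@H](C)C1 | intermediate
22 | cyclobutene photoadduct: C2–C3 and C1–C8 bonds formed on the ring face anti to C9, γ-lactone on C3/C2, C1=C2 cyclobutene, C8 tertiary acetate | CC(=O)O[C@@]12C[C@H](C)[C@H]3C[C@H]3[C@]1(C(=O)OC4)C4=C2[C@@H](CO[Si](C)(C)C(C)(C)C)CCC=C(C)C | intermediate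
23 | sodium dienolate of 24 (O–C8=C1–C2=C3–C10=O) | [Na+].[O-]C1=C([C@@H](CO[Si](C)(C)C(C)(C)C)CCC=C(C)C)C2=C(C(=O)OC2)[C@@H]2C[C@@H]2[C@@H](C)C1 | intermediate
24 | (1R,4R,5R,6S,13S)-C8-keto butenolide TBS ether: ring C1–C8 with C2=C3 shared with the butenolide, cyclopropane C4–C9–C5, 6-methyl, 8-oxo, C1 bearing CH(CH2OTBS)(4-methylpent-3-enyl) (key-step product) | CC(C)(C)[Si](C)(C)OC[C@@H](CCC=C(C)C)[C@@H]1C2=C(C(=O)OC2)[C@@H]2C[C@@H]2[C@@H](C)CC1=O | intermediate
25 | (1R,4R,5R,6S,8S,13S)-C8 alcohol TBS ether (OH cis to the side chain) | CC(C)(C)[Si](C)(C)OC[C@@H](CCC=C(C)C)[C@@H]1C2=C(C(=O)OC2)[C@@H]2C[C@@H]2[C@@H](C)C[C@@H]1O | intermediate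
26 | (1R,4R,5R,6S,8S,13S)-C8,C14-diol | OC[C@@H](CCC=C(C)C)[C@@H]1C2=C(C(=O)OC2)[C@@H]2C[C@@H]2[C@@H](C)C[C@@H]1O | intermediate
27 | CNP0267808.2, (1R,4R,5R,6S,8S,13S)-C14 acetate | CC(=O)OC[C@@H](CCC=C(C)C)[C@@H]1C2=C(C(=O)OC2)[C@@H]2C[C@@H]2[C@@H](C)C[C@@H]1O | target

Total step count: 19. Longest linear sequence: 14 steps (steps 6–13, then 14–19); the ring fragment contributes 5 steps (steps 1–5).

Steps most likely to fail

1. Step 16. The ester may stay in its Z rotamer throughout the short triplet lifetime. The excited enoate would then only decay, or slowly drift into acyl migration of the enol acetate or opening of the cyclopropane before C3 and C2 can bond.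
The fallback sets out from 20 and comes back at 24, and it makes the two bonds one after the other with known reactions. An In(NTf2)3-catalysed Conia-ene cycloisomerisation of 20 in hot toluene joins C3 to C2. Here the metal enolate lives long enough for the ester to rotate, and the product is the spiro (Z)-alkylidene lactone F1. Direct, unsensitised irradiation of this β,γ-unsaturated ketone near 300 nm in benzene then brings about the photochemical 1,3-acyl shift. C8 moves from C3 to C1, which is the known two-carbon ring expansion of 2-alkenylcycloalkanones. This gives 24 after the same amine equilibration at C1.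

2. Step 17. Hydride delivery may show poor facial selectivity on the flexible eight-membered ring. Enolisation or drift of the acidic C1 centre may also compete with reduction.

3. Step 4. The conjugated C4=C5 may react sluggishly, the diene may be lost to oxidative aromatisation, or face discrimination by a single allylic methyl group may be insufficient.
The fallback sets out from 1 and comes back at 8, and it moves the cyclopropanation to an isolated alkene with a directing ketal.
- Sulfinylation of 1 at the less hindered α-carbon under equilibrating conditions (NaH, methyl benzenesulfinate, THF) gives (5R)-5-methyl-2-(phenylsulfinyl)cyclohexan-1-one F2.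
- Thermolysis of F2 in refluxing toluene over CaCO3 gives (R)-5-methylcyclohex-2-en-1-one F3.
- Ketalisation with ethylene glycol and TsOH under Dean–Stark conditions moves the alkene out of conjugation to (9S)-9-methyl-1,4-dioxaspiro[4.5]dec-7-ene F4.
- Simmons–Smith cyclopropanation, now guided by the pseudoaxial ketal oxygen as well as by the methyl group, gives (1S,5S,6R)-5-methylspiro[bicyclo[4.1.0]heptane-3,2'-[1,3]dioxolane] F5.
- Aqueous HCl in THF releases (1S,5S,6R)-5-methylbicyclo[4.1.0]heptan-3-one F6.
- Carbomethoxylation with NaH and (MeO)2CO should settle at C3, where the enolate is conjugated with the cyclopropane and less crowded than beside the methyl-bearing carbon. This gives 8.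

Further compounds
F1 | step 16 | spiro (Z)-alkylidene lactone: C3 quaternary and shared by the 3-oxobicyclo[4.1.0]heptane and a γ-lactone whose C2 carries the exocyclic C2=C1H–C13 alkene, C2 bonded anti to C9 | O=C1C[C@H](C)[C@H]2C[C@H]2[C@@]13C(=O)OC/C3=C\[C@@H](CO[Si](C)(C)C(C)(C)C)CCC=C(C)C
F2 | step 4 | (5R)-5-methyl-2-(phenylsulfinyl)cyclohexan-1-one | O=C1C[C@H](C)CCC1S(=O)c1ccccc1
F3 | step 4 | (R)-5-methylcyclohex-2-en-1-one | O=C1C=CC[C@@H](C)C1
F4 | step 4 | (9S)-9-methyl-1,4-dioxaspiro[4.5]dec-7-ene | C[C@H]1CC2(CC=C1)OCCO2
F5 | step 4 | (1S,5S,6R)-5-methylspiro[bicyclo[4.1.0]heptane-3,2'-[1,3]dioxolane] | O1CCOC12C[C@@H]3C[C@@H]3[C@@H](C)C2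
F6 | step 4 | (1S,5S,6R)-5-methylbicyclo[4.1.0]heptan-3-one | O=C1C[C@@H]2C[C@@H]2[C@@H](C)C1
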